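**Strategy.** Each carbon of the C8–C8'' axis sits in ring A between the oxygen-bearing carbons C7 and C8a, the position of a γ-acylated acetoacetate γ-carbon. The axis is therefore taken as the preformed central C–C bond of a succinyl unit, and both A rings are grown around it. The precursor is the fourfold silylated bis-dienol ether of dimethyl 3,6-dioxooctanedioate. With two molecules of 3,3-diethoxyacryloyl chloride it should undergo a double formal [3+3] cyclocondensation that forms C7–C8 and C4a–C5 in each half and closes both A rings. C5 is left as an ether, C7 and C8a as phenols, and the ester becomes C4 of ring C.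

Key step: step 6

Remark: the target is drawn without a descriptor for the C8–C8'' axis, so the racemic atropisomer is taken as the goal. A-ring carbons carry flavone numbers (C4a to C8a) from the precursor stage onward.

**Step 1**
Reactants: 1 succinyl chloride; 2 2,2-dimethyl-1,3-dioxane-4,6-dione (Meldrum's acid)
Product: 4 dimethyl 3,6-dioxooctanedioate, via bis-acylated Meldrum's acid adduct 3 (not isolated)
Conditions: pyridine, CH2Cl2, 0 → 20 °C; then MeOH, reflux
Reagents that add atoms: methanol, CO
Why: Twofold C-acylation of Meldrum's acid by the diacid chloride and thermal methanolysis of each acyl Meldrum's acid (loss of acetone and CO2) is the standard Meldrum's acid β-keto ester synthesis, run on both ends of the succinyl unit.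

**Step 2**
Reactants: 4 dimethyl 3,6-dioxooctanedioate
Product: 5 dimethyl 3,6-bis(trimethylsilyloxy)octa-2,6-dienedioate
Conditions: Me3SiCl, Et3N, toluene, 20 °C
Reagents that add atoms: chlorotrimethylsilane, C[Si](C)(C)Cl
Why: The strongly enolised β-keto ester units are O-silylated under soft enolisation (amine base, silyl chloride), the first stage of the usual preparation of 1,3-bis(silyloxy)-1,3-dienes, and the weak base should spare the 1,4-diketone from aldol closure.

**Step 3**
Reactants: 5 dimethyl 3,6-bis(trimethylsilyloxy)octa-2,6-dienedioate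
Product: 6 1,8-dimethoxy-1,3,6,8-tetrakis(trimethylsilyloxy)octa-1,3,5,7-tetraene
Conditions: LiN(iPr)2, Me3SiCl (in situ quench), THF, −78 → 20 °C; filter under Ar, use crude
Reagents that add atoms: chlorotrimethylsilane, C[Si](C)(C)Cl
Why: γ-Deprotonation of each β-silyloxy enoate by the lithium amide with immediate O-silylation of the ester dienolate is the standard second stage of bis(silyloxy)diene synthesis, and the in situ quench means that no species with two adjacent carbanionic centres has to form.

**Step 4**
Reactants: 7 ethyl 3,3-diethoxyacrylate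
Product: 8 potassium 3,3-diethoxyacrylate
Conditions: KOH (1.0 equiv), EtOH, 20 °C; evaporate, dry by toluene azeotrope, no acidification
Reagents that add atoms: potassium hydroxide, [K+].[OH-]
Why: Ester saponification by acyl–oxygen cleavage leaves the base-stable ketene acetal untouched, and isolating the dry potassium salt avoids the free acid, which would protonate its own acetal.

**Step 5**
Reactants: 8 potassium 3,3-diethoxyacrylate
Product: 9 3,3-diethoxyacryloyl chloride
Conditions: (COCl)2 (1.0 equiv), CH2Cl2, −20 → 0 °C; filter under Ar, use the cold solution at once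
Reagents that add atoms: oxalyl chloride, O=C(Cl)C(Cl)=O
Why: A dry carboxylate salt is converted by oxalyl chloride into the acyl chloride with release of only KCl, CO and CO2 (standard acid chloride formation), so no HCl arises that could attack the ketene acetal.

**Step 6**
Reactants: 6 1,8-dimethoxy-1,3,6,8-tetrakis(trimethylsilyloxy)octa-1,3,5,7-tetraene; 9 3,3-diethoxyacryloyl chloride (2.3 equiv)
Product: 11 dimethyl 4,4'-diethoxy-2,2',6,6'-tetrahydroxybiphenyl-3,3'-dicarboxylate, via twofold C8-acylated bis(silyl enol ether) 10 (not isolated)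
Conditions: 2,6-di-tert-butylpyridine (0.2 equiv), CH2Cl2, −78 → 0 °C; then Me3SiOTf (0.3 equiv), 0 → 20 °C; 1 M HCl, MeOH work-up
Reagents that add atoms: none
Why: Proposed new method: each diene terminus (C8, C8''), the most nucleophilic site of a 1,3-bis(silyloxy)-1,3-diene, should attack the acyl chloride carbon of 9 without Lewis acid and lose Me3SiCl to give 10; Me3SiOTf then silylates each C7 carbonyl, which turns the β,β-diethoxy enone into a dialkoxycarbenium ion at C5 that is captured by the remaining silyl enol ether carbon C4a, and loss of EtOSiMe3 followed by two enolisations aromatises each ring. The closest known chemistry is the formal [3+3] cyclocondensation of 1,3-bis(silyloxy)-1,3-dienes with 3-alkoxy- or 3-silyloxy-enones to salicylates, together with their terminal C-acylation by acid chlorides to 3,5-dioxo esters; new are the twofold version on a γ,γ'-linked bis-diene and a ketene acetal acid chloride as the 1,3-dielectrophile. Both A rings close in the same way, by 6-endo-trig conjugate addition–elimination of C4a at C5 (the attacked C5=C6 bond lies inside the new ring), so that C4a–C5 follows C7–C8 in each half. No stereocentre is created: the two CH centres of 10 and all alkene geometry vanish on aromatisation, and the axis forms as a racemate. The step needs the acyl carbon at C7 and the acetal carbon at C5, which the much higher electrophilicity of the COCl group toward the uncatalysed diene terminus secures, so that C5 keeps its ether and only the C8a hydroxyl can later become O1. Closure through carbon and not oxygen is favoured because the C8a oxygen stays silylated while C4a is the nucleophilic enol ether carbon, and holding back the Lewis acid until both acylations are over keeps the second terminus from having to react next to a finished aryl ring.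

**Step 7**
Reactants: 11 dimethyl 4,4'-diethoxy-2,2',6,6'-tetrahydroxybiphenyl-3,3'-dicarboxylate
Product: 12 dimethyl 4,4'-diethoxy-2,2'-dihydroxy-6,6'-dimethoxybiphenyl-3,3'-dicarboxylate
Conditions: MeI (2.2 equiv), K2CO3 (2.2 equiv), acetone, 20 → 40 °C
Reagents that add atoms: iodomethane, CI
Why: The C7 hydroxyls, para to the ester and not hydrogen-bonded, are more acidic and more nucleophilic than the C8a hydroxyls chelated to the ester carbonyl, so Williamson etherification with limited base and MeI should stop at the 7,7''-dimethyl ether, as in the 4-O-selective alkylation of 2,4-dihydroxybenzoates.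

**Step 8**
Reactants: 12 dimethyl 4,4'-diethoxy-2,2'-dihydroxy-6,6'-dimethoxybiphenyl-3,3'-dicarboxylate; 13 4-benzyloxyacetophenone (6 equiv)
Product: 15 2,2'-bis[4-(benzyloxy)phenyl]-5,5'-diethoxy-7,7'-dimethoxy-4H,4'H-[8,8'-bichromene]-4,4'-dione, via bis(β-diketone) 14 (not isolated)
Conditions: LiN(SiMe3)2 (8.5 equiv), THF, −78 → 50 °C; 1 M HCl; then crude 14 in AcOH, H2SO4 (cat.), 90 °C
Reagents that add atoms: none
Why: Crossed Claisen condensation of the lithium enolate of 13 with each salicylate ester (the excess base covers the phenoxides and the acidic diketone products) gives the o-hydroxyaryl β-diketone, and acid-catalysed cyclodehydration, the ring closure of the Baker–Venkataraman flavone route, can use only the free C8a hydroxyl because C5 is blocked as its ethyl ether, which places O1 next to C8.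

**Step 9**
Reactants: 15 2,2'-bis[4-(benzyloxy)phenyl]-5,5'-diethoxy-7,7'-dimethoxy-4H,4'H-[8,8'-bichromene]-4,4'-dione
Product: 16 5,5'-dihydroxy-2,2'-bis(4-hydroxyphenyl)-7,7'-dimethoxy-4H,4'H-[8,8'-bichromene]-4,4'-dione (CNP0151059.0)
Conditions: BCl3 (8 equiv), C6HMe5 (6 equiv), CH2Cl2, −78 → 20 °C; MeOH, then H2O
Reagents that add atoms: none
Why: Lewis acid ether cleavage by BCl3 removes the benzyl groups (the benzyl cation is trapped by pentamethylbenzene) and, through chelation to the C4 carbonyl, dealkylates only the peri C5 ethoxy groups, while the unchelated C7 methyl ethers should stay intact.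

**Compound list**
1 | succinyl chloride | O=C(Cl)CCC(Cl)=O | starting material
2 | 2,2-dimethyl-1,3-dioxane-4,6-dione (Meldrum's acid) | CC1(C)OC(=O)CC(=O)O1 | starting material
3 | 5,5'-(1,4-dihydroxybutane-1,4-diylidene)bis(2,2-dimethyl-1,3-dioxane-4,6-dione), enol form of the bis-acylated Meldrum's acid adduct | CC1(C)OC(=O)C(=C(O)CCC(O)=C2C(=O)OC(C)(C)OC2=O)C(=O)O1 | intermediate (not isolated)
4 | dimethyl 3,6-dioxooctanedioate | COC(=O)CC(=O)CCC(=O)CC(=O)OC | intermediate
5 | dimethyl 3,6-bis(trimethylsilyloxy)octa-2,6-dienedioate (alkene geometry undefined, immaterial) | COC(=O)C=C(O[Si](C)(C)C)CCC(O[Si](C)(C)C)=CC(=O)OC | intermediate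
6 | 1,8-dimethoxy-1,3,6,8-tetrakis(trimethylsilyloxy)octa-1,3,5,7-tetraene (alkene geometry undefined, immaterial) | COC(O[Si](C)(C)C)=CC(O[Si](C)(C)C)=CC=C(O[Si](C)(C)C)C=C(OC)O[Si](C)(C)C | intermediate (key step precursor)
7 | ethyl 3,3-diethoxyacrylate | CCOC(=O)C=C(OCC)OCC | starting material
8 | potassium 3,3-diethoxyacrylate | [K+].[O-]C(=O)C=C(OCC)OCC | intermediate
9 | 3,3-diethoxyacryloyl chloride | CCOC(OCC)=CC(=O)Cl | intermediate (key step precursor)
10 | dimethyl 4,5-bis(3,3-diethoxyacryloyl)-3,6-bis(trimethylsilyloxy)octa-2,6-dienedioate (two CH centres and alkene geometry undefined, immaterial) | COC(=O)C=C(O[Si](C)(C)C)C(C(=O)C=C(OCC)OCC)C(C(=O)C=C(OCC)OCC)C(O[Si](C)(C)C)=CC(=O)OC | intermediate (not isolated)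
11 | dimethyl 4,4'-diethoxy-2,2',6,6'-tetrahydroxybiphenyl-3,3'-dicarboxylate (racemic axis) | CCOc1cc(O)c(-c2c(O)cc(OCC)c(C(=O)OC)c2O)c(O)c1C(=O)OC | intermediate (key step product)
12 | dimethyl 4,4'-diethoxy-2,2'-dihydroxy-6,6'-dimethoxybiphenyl-3,3'-dicarboxylate (racemic axis) | CCOc1cc(OC)c(-c2c(OC)cc(OCC)c(C(=O)OC)c2O)c(O)c1C(=O)OC | intermediate
13 | 4-benzyloxyacetophenone | CC(=O)c1ccc(OCc2ccccc2)cc1 | starting material
14 | 1,1'-(4,4'-diethoxy-2,2'-dihydroxy-6,6'-dimethoxybiphenyl-3,3'-diyl)bis{3-[4-(benzyloxy)phenyl]propane-1,3-dione} (keto–enol mixture) | CCOc1cc(OC)c(-c2c(OC)cc(OCC)c(C(=O)CC(=O)c3ccc(OCc4ccccc4)cc3)c2O)c(O)c1C(=O)CC(=O)c1ccc(OCc2ccccc2)cc1 | intermediate (not isolated)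
15 | 2,2'-bis[4-(benzyloxy)phenyl]-5,5'-diethoxy-7,7'-dimethoxy-4H,4'H-[8,8'-bichromene]-4,4'-dione (racemic axis) | COc1cc(OCC)c2c(=O)cc(-c3ccc(OCc4ccccc4)cc3)oc2c1-c1c(OC)cc(OCC)c2c(=O)cc(-c3ccc(OCc4ccccc4)cc3)oc12 | intermediate
16 | 5,5'-dihydroxy-2,2'-bis(4-hydroxyphenyl)-7,7'-dimethoxy-4H,4'H-[8,8'-bichromene]-4,4'-dione (racemic axis) | COc1cc(O)c2c(=O)cc(-c3ccc(O)cc3)oc2c1-c1c(OC)cc(O)c2c(=O)cc(-c3ccc(O)cc3)oc12 | target

**Step count.** Total: 9 steps. Longest linear sequence: 7 steps (steps 1, 2, 3, 6, 7, 8, 9).

**Steps most likely to fail**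

1. Step 6. What may go wrong: incomplete acylation of the second terminus beside the first, ring closure through oxygen to a 2-ethoxy-4-pyranone instead of through C4a, or breakdown of the ketene acetal before it is captured. The fallback uses known reactions only and makes the biaryl bond by coupling two finished flavone halves. It sets out from 13, which is C-acylated with dimethyl carbonate (NaH, toluene, reflux) to methyl 3-[4-(benzyloxy)phenyl]-3-oxopropanoate F1. Thermal Simonis-type condensation of F1 with phloroglucinol (neat, 240 °C) should give 2-[4-(benzyloxy)phenyl]-5,7-dihydroxy-4H-chromen-4-one F2. Exhaustive methylation (Me2SO4, K2CO3, acetone, reflux) should give 2-[4-(benzyloxy)phenyl]-5,7-dimethoxy-4H-chromen-4-one F3. Iodination with benzyltrimethylammonium dichloroiodate (CaCO3, CH2Cl2–MeOH), which is directed to C8 when O5 is alkylated, should give 2-[4-(benzyloxy)phenyl]-8-iodo-5,7-dimethoxy-4H-chromen-4-one F4. Ullmann homocoupling (activated copper powder, DMF, 150 °C) should give 2,2'-bis[4-(benzyloxy)phenyl]-5,5',7,7'-tetramethoxy-4H,4'H-[8,8'-bichromene]-4,4'-dione F5. BCl3 and C6HMe5 under the conditions of step 9 then remove the chelated 5-methyl and the benzyl groups, and the route is rejoined at 16.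

2. Step 5. What may go wrong: ionisation of the C–Cl bond of the push–pull acid chloride, followed by loss of chloroethane to an alkoxycarbonyl ketene, or self-acylation at the acetal α-carbon, before the diene is added. The fallback replaces the acyl chloride by a different class of acyl donor and sets out from 8. Cyanuric fluoride in MeCN at 0 °C should convert the salt into 3,3-diethoxyacryloyl fluoride F6, whose C–F bond does not ionise, so that it can be purified and stored. F6 then takes the place of 9 in step 6, the C–F bond being activated only in the presence of diene 6 by catalytic Me3SiOTf with formation of Me3SiF, and the route is rejoined at 11.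

3. Step 8. What may go wrong: the enolate fails to add to an ester that is flanked by two ortho oxygens and further deactivated by the adjacent phenoxide, so that ester is recovered and the ketone self-condenses. The fallback removes the phenoxide and sets out from 12. The C8a hydroxyls are capped as methoxymethyl ethers (NaH, MeOCH2Cl, DMF) to give dimethyl 4,4'-diethoxy-6,6'-dimethoxy-2,2'-bis(methoxymethoxy)biphenyl-3,3'-dicarboxylate F7. F7 should undergo the Claisen condensation with the enolate of 13 in the way of fully O-alkylated 2,4,6-trioxygenated benzoates, giving 1,1'-[4,4'-diethoxy-6,6'-dimethoxy-2,2'-bis(methoxymethoxy)biphenyl-3,3'-diyl]bis{3-[4-(benzyloxy)phenyl]propane-1,3-dione} F8. HCl in MeOH, then AcOH with catalytic H2SO4 at 90 °C, removes the acetals and cyclodehydrates, and the route is rejoined at 15.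

**Further compounds**
F1 | step 6 | methyl 3-[4-(benzyloxy)phenyl]-3-oxopropanoate | COC(=O)CC(=O)c1ccc(OCc2ccccc2)cc1
F2 | step 6 | 2-[4-(benzyloxy)phenyl]-5,7-dihydroxy-4H-chromen-4-one | O=c1cc(-c2ccc(OCc3ccccc3)cc2)oc2cc(O)cc(O)c12
F3 | step 6 | 2-[4-(benzyloxy)phenyl]-5,7-dimethoxy-4H-chromen-4-one | COc1cc(OC)c2c(=O)cc(-c3ccc(OCc4ccccc4)cc3)oc2c1
F4 | step 6 | 2-[4-(benzyloxy)phenyl]-8-iodo-5,7-dimethoxy-4H-chromen-4-one | COc1cc(OC)c2c(=O)cc(-c3ccc(OCc4ccccc4)cc3)oc2c1I
F5 | step 6 | 2,2'-bis[4-(benzyloxy)phenyl]-5,5',7,7'-tetramethoxy-4H,4'H-[8,8'-bichromene]-4,4'-dione | COc1cc(OC)c2c(=O)cc(-c3ccc(OCc4ccccc4)cc3)oc2c1-c1c(OC)cc(OC)c2c(=O)cc(-c3ccc(OCc4ccccc4)cc3)oc12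
F6 | step 5 | 3,3-diethoxyacryloyl fluoride | CCOC(OCC)=CC(F)=O
F7 | step 8 | dimethyl 4,4'-diethoxy-6,6'-dimethoxy-2,2'-bis(methoxymethoxy)biphenyl-3,3'-dicarboxylate | CCOc1cc(OC)c(-c2c(OC)cc(OCC)c(C(=O)OC)c2OCOC)c(OCOC)c1C(=O)OC
F8 | step 8 | 1,1'-[4,4'-diethoxy-6,6'-dimethoxy-2,2'-bis(methoxymethoxy)biphenyl-3,3'-diyl]bis{3-[4-(benzyloxy)phenyl]propane-1,3-dione} | CCOc1cc(OC)c(-c2c(OC)cc(OCC)c(C(=O)CC(=O)c3ccc(OCc4ccccc4)cc3)c2OCOC)c(OCOC)c1C(=O)CC(=O)c1ccc(OCc2ccccc2)cc1
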